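**The problem**

The target 18 joins two six-membered carbocycles through one sp3 methine carbon that also carries an isobutyl group. Ring A is a hexasubstituted benzene with three hydroxyls, a methyl group and a 3-phenylpropanoyl ketone. Ring B is the enolised 2,2,6,6-tetramethylcyclohexane-1,3,5-trione (syncarpyl) unit. The methine is the only stereocentre, (S) in 18, so nothing in the molecule can direct it; it has to come from a catalyst or from a resolution. It is also the most fragile position: it lies between an ortho-phenol of ring A and the vinylogous acid of ring B, so acid, heat or a buffered medium can ionise it to an ortho-quinone methide and return racemic material. Ring A has no free position, so its three carbon substituents must be placed in an order that the directing effects of a phloroglucinol allow, and its phenols must be told apart from those of any second phenolic ring. The β-triketone of ring B has quaternary carbons between its carbonyls and opens by retro-Claisen attack of hard nucleophiles. The key step rests on the oxygen pattern of ring B: in triketone numbering C1, C3 and C5 carry oxygen, C2 carries the methine, and C4 and C6 carry the two methyl pairs that exhaustive C-methylation of a 2-substituted phloroglucinol would install. The same pattern on ring A puts a hydroxyl ortho to the methine carbon, which makes an ortho-quinone methide available as the electrophile for joining the rings.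

**Retrosynthesis**

18 to 16. The two O–benzyl bonds on ring A are cut last. Benzyl is chosen because neutral hydrogenolysis touches neither the methine nor the ketone nor the triketone; methyl ethers would need a strong Lewis acid and silyl ethers would not survive methoxide. Compound 16 differs from 18 only in these two ethers. The forward step must not reduce the aryl ketone.

16 to 12. The four C–CH3 bonds at C4 and C6 of ring B are cut, two at each carbon. This turns the triketone back into a 2,4,6-trihydroxyphenyl ring, so that 12 is a bis(aryl)alkane built from two phloroglucinols. The neighbouring cut, methine to ring B of 16 (quinone methide plus syncarpic acid), is one step shorter. It is set aside as the fallback because the strongly acidic triketone can drive an uncatalysed, racemic addition, whereas phloroglucinol is a neutral arene nucleophile that a chiral acid can organise. The forward reaction must methylate carbon rather than oxygen, ring B rather than ring A, stop at four methyl groups and leave the methine alone. No ring is formed.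

12 to 9 and 10, through 11. The bond between the methine and ring B is cut. Phloroglucinol 10 has three equivalent carbons, so no regiochemistry arises. The electrophile is the ortho-quinone methide 11, formed from carbinol 9 by loss of water. Cutting the methine–ring A bond instead would require a ring B quinone methide with three differentiated phenols and a hexasubstituted ring A as nucleophile. Cutting the methine–isobutyl bond would require asymmetric alkyl addition to an aryl-substituted quinone methide, which has less precedent. The precursor 9 is racemic and carries no stereochemical burden. The forward step must select one face of 11 and stop at mono-alkylation of 10.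

9 to 7 and 8. The bond between the carbinol carbon and the isobutyl CH2 is cut, giving aldehyde 7 and isobutylmagnesium bromide 8. Direct hydroxyalkylation of the arene with 3-methylbutanal would form the same carbinol, but phenol–aldehyde condensations run on to bis-adducts because the carbinol ionises faster than the aldehyde reacts. The forward step must add to the aldehyde and spare the ketone.

7 to 5. Two O–benzyl bonds are cut. The hydroxyl left free in 7 lies between the formyl and the acyl group; it is the one ortho to the future methine and the one needed for quinone methide formation. The forward step must leave that hydroxyl unreacted.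

5 to 3, through 4. The ring–CHO bond is cut. After acylation only one ring carbon of 3 is free, so formylation has no choice of position.

3 to 1 and 2. The ring–acyl bond is cut. The two free carbons of 2,4,6-trihydroxytoluene 1 are equivalent, so acylation with 3-phenylpropanoyl chloride 2 gives one ketone. Acylating before formylating avoids passing an aldehyde through AlCl3.

**Roads not taken**

Alternative 1: Ring A is disconnected across two ring bonds into siloxyalkyne A2, which carries the stereocentre and the finished ring B as its enol methyl ether, and cyclobutenone A3. On heating, A3 would open to a vinylketene, add to A2, reopen and close by six-electron electrocyclisation to the phenol A1 (Danheiser benzannulation).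
- Merits: the substitution pattern of ring A is fixed by the annulation, not by directing effects. Ring B is never a phenol, so it never has to be told apart from ring A.
- Weak points: the stereocentre of A2 is propargylic and also the γ-position of a vinylogous ester, so the heat of the annulation invites propargyl–allenyl isomerisation and loss of configuration. A2 must itself be made enantiopure over several steps. A1 still lacks the ketone, so a Friedel–Crafts acylation at its last ring C–H would follow. Three different oxygen substituents must then be removed, among them an aryl ethyl ether that yields only to a strong Lewis acid, which the methine is unlikely to survive.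
- Comparison: this road is better than the chosen plan in two respects: no ring A phenoxide ever meets a methylating agent, and no selective benzylation is needed. The chosen plan sets against this seven steps from purchasable phenols, a stereocentre formed by a catalyst in the bond-forming step and not heated afterwards, and protecting groups that leave by hydrogenolysis.

Alternative 2: The three aryl C–O bonds of ring A are cut. The trifluoroaryl ketone A5, with ring B and the stereocentre in place, would be treated with sodium benzyloxide A6 in a hot polar aprotic solvent to give A4 by three addition–eliminations.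
- Merits: fluorine is a small, inert placeholder, so no phenol needs protection while the skeleton is built. A fluorinated ring cannot form a quinone methide, so the methine is safe until the end. Only deprotection follows the key step, as in the chosen plan.
- Weak points: each benzyloxy group introduced deactivates the ring for the next substitution. The only activating group is one ketone, twisted out of conjugation by two ortho substituents. The third substitution would need forcing conditions, under which A6 can add to the enol ether of ring B, open the β-triketone by retro-Claisen cleavage, enolise the ketone and deprotonate the methine, which is benzylic to an electron-poor arene.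
- Comparison: this road matches the chosen plan after the key step and is better at keeping the methine inert during assembly. The chosen plan sets against this that all ring A oxygens arrive with starting material 1, and that its strongest base is methoxide at room temperature on a substrate whose two rings are both held as anions.

Alternative 3: Ring B is cut at C1–C6 and C2–C3 (triketone numbering) into dihydrocoumarin A8 and keto ester A9. The lithium enolate of A9 would acylate on the lactone carbonyl of A8 and release the ring A phenoxide; the methylene of the new ketone would then close onto the ester to give A7.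
- Merits: the stereocentre of A8 could come from asymmetric conjugate addition to a coumarin or from asymmetric hydrogenation. Both have a broader record with alkyl substituents than acid-catalysed quinone methide arylation, and in this respect the road is better than the chosen one. Ring B is built with its methyl groups in place, so C- versus O-methylation and over-methylation do not arise.
- Weak points: a fully substituted enolate carbon must acylate a lactone that has its own acidic CH2, so proton transfer competes. The intermediate diketone has a quaternary carbon between its carbonyls and can be cleaved by the liberated phenoxide or methoxide. A7 lacks the ring A ketone, so a late Friedel–Crafts acylation between two benzyl ethers and next to the acid-labile methine would be needed.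
- Comparison: the chosen plan sets against the better stereocentre precedent that the ketone is installed in step 1 on a simple arene, that ring B is made from phloroglucinol and iodomethane in one operation, and that the route is shorter.

Key step: step 6

Remarks on the chemistry (assumptions):
- The sense of induction of the phosphoric acid in step 5 cannot be predicted with certainty for this quinone methide; the route is written for the catalyst enantiomer that delivers the (R) methine of 12.
- The methine has the same spatial arrangement from 12 to 18; its descriptor is (R) while ring B is aromatic (12–14) and (S) once ring B is dearomatised (15–18), because the ring B carbon then outranks ring A.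
- In steps 3, 6 and 7 one event is repeated; the partly reacted compounds 6, 13–15 and 17 are drawn for one assumed order, which does not affect the product.

**Route**

Step 1
Reactants: 1 2,4,6-trihydroxytoluene; 2 3-phenylpropanoyl chloride
Product: 3 1-(2,4,6-trihydroxy-3-methylphenyl)-3-phenylpropan-1-one
Conditions: AlCl3 (4 equiv), PhNO2, rt to 60 °C; then ice, aq. HCl
Reagents that add atoms: none
Why: Friedel–Crafts acylation of a phloroglucinol; the two free ring carbons of 1 are equivalent, and the aluminium-chelated ketone deactivates the ring against a second acylation.

Step 2
Reactants: 3 1-(2,4,6-trihydroxy-3-methylphenyl)-3-phenylpropan-1-one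
Product: 5 2,4,6-trihydroxy-3-methyl-5-(3-phenylpropanoyl)benzaldehyde, via α-chloro ether 4 (not isolated)
Conditions: Cl2CHOMe (1.2 equiv), TiCl4 (4 equiv), CH2Cl2, −10 to 0 °C; then 1 M HCl
Reagents that add atoms: dichloromethyl methyl ether, COC(Cl)Cl; water, O
Why: Rieche formylation: the titanium phenoxide of 3 attacks the oxocarbenium ion at the only free ring carbon and the α-chloro ether 4 is hydrolysed on work-up; the Lewis-acid route leaves the ketone CH2 alone, where a Vilsmeier reagent could condense with it towards a chromone.

Step 3
Reactants: 5 2,4,6-trihydroxy-3-methyl-5-(3-phenylpropanoyl)benzaldehyde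
Product: 7 2,4-bis(benzyloxy)-6-hydroxy-3-methyl-5-(3-phenylpropanoyl)benzaldehyde, via mono-O-benzyl ether 6 (not isolated)
Conditions: BnBr (2.1 equiv), K2CO3, DMF, 0 °C to rt
Reagents that add atoms: benzyl bromide, BrCc1ccccc1
Why: Williamson ether synthesis; the hydroxyl between the two carbonyl groups is hydrogen-bonded to both and shielded on both sides, so the two hydroxyls next to the methyl group are expected to react first, and two equivalents of benzyl bromide stop there.

Step 4
Reactants: 7 2,4-bis(benzyloxy)-6-hydroxy-3-methyl-5-(3-phenylpropanoyl)benzaldehyde; 8 isobutylmagnesium bromide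
Product: 9 rac-1-[2,4-bis(benzyloxy)-6-hydroxy-5-(1-hydroxy-3-methylbutyl)-3-methylphenyl]-3-phenylpropan-1-one
Conditions: 8 (2.5 equiv), LaCl3·2LiCl, THF, −78 to −30 °C; then aq. NH4Cl, cold; used without storage
Reagents that add atoms: none
Why: Grignard addition: the first equivalent forms the magnesium phenoxide and the second adds to the aldehyde, which is far more electrophilic than the doubly ortho-substituted, phenoxide-conjugated aryl ketone; LaCl3·2LiCl favours 1,2-addition over enolisation and β-hydride reduction. The carbinol centre is racemic and is erased in step 5.

Step 5
Reactants: 9 rac-1-[2,4-bis(benzyloxy)-6-hydroxy-5-(1-hydroxy-3-methylbutyl)-3-methylphenyl]-3-phenylpropan-1-one; 10 phloroglucinol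
Product: 12 1-{2,4-bis(benzyloxy)-6-hydroxy-3-methyl-5-[(1R)-3-methyl-1-(2,4,6-trihydroxyphenyl)butyl]phenyl}-3-phenylpropan-1-one, via ortho-quinone methide 11 (not isolated)
Conditions: TRIP [3,3'-bis(2,4,6-triisopropylphenyl)-1,1'-binaphthyl-2,2'-diyl hydrogen phosphate] (10 mol%, whichever enantiomer leads to (R)-12), 10 (5 equiv), 4 Å MS, PhMe/EtOAc, 0 °C
Reagents that add atoms: none
Why: Chiral Brønsted acid catalysed asymmetric Friedel–Crafts alkylation through an ortho-quinone methide: the phosphoric acid dehydrates 9 to 11, then holds the carbonyl oxygen of 11 and a hydroxyl of 10 by hydrogen bonds inside its aryl pocket so that the arene carbon adds to one face of the exocyclic C=C, setting the methine as (R). All three carbons of 10 are equivalent, and the excess of 10 suppresses a second alkylation.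

Step 6
Reactants: 12 1-{2,4-bis(benzyloxy)-6-hydroxy-3-methyl-5-[(1R)-3-methyl-1-(2,4,6-trihydroxyphenyl)butyl]phenyl}-3-phenylpropan-1-one
Product: 16 4-{(1S)-1-[2,4-bis(benzyloxy)-6-hydroxy-3-methyl-5-(3-phenylpropanoyl)phenyl]-3-methylbutyl}-5-hydroxy-2,2,6,6-tetramethylcyclohex-4-ene-1,3-dione, via monomethyl compound 13 (not isolated), via dimethyl compound 14 (not isolated), via trimethyl dienone 15 (not isolated)
Conditions: NaOMe (6.5 equiv), MeI (4.4 equiv, in portions), degassed MeOH, Ar, 0 °C to rt; then poured into cold 1 M HCl
Reagents that add atoms: iodomethane, CI
Why: This is the exhaustive C-methylation of a phloroglucinol, the reaction by which acylphloroglucinols are converted into syncarpic-acid-type β-triketones. Methoxide ionises the phenols of ring B, and the polyphenoxide attacks iodomethane through carbon because in methanol the oxygens are hydrogen-bonded and sodium-paired while the ring carbons between two oxygens carry high charge density. The two free carbons are methylated once each (13, 14); the third methyl breaks aromaticity (15) and leaves a vinylogous acid that is deprotonated again and methylated at the remaining CH(CH3) carbon to give 16. No ring is closed and no stereocentre is formed; the methine is not deprotonated, and with ring A held as a phenoxide and ring B as a polyanion or enolate, cleavage of a methine–ring bond, which needs a neutral keto tautomer of one ring, is closed off while base is present. Ring B reacts in preference to ring A because ring A has no unsubstituted carbon, two of its oxygens are benzylated and the third is a ketone-chelated phenoxide flanked by two substituents. The reaction should stop at four methyl groups because the only nucleophilic carbon left in 16 is C2 of the triketone, which carries the branched methine substituent and is shielded on both sides; iodomethane is kept near four equivalents so that the slower O-methylations and a fifth C-methylation do not start. Air is excluded because polyphenoxides and syncarpyl enolates take up oxygen.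

Step 7
Reactants: 16 4-{(1S)-1-[2,4-bis(benzyloxy)-6-hydroxy-3-methyl-5-(3-phenylpropanoyl)phenyl]-3-methylbutyl}-5-hydroxy-2,2,6,6-tetramethylcyclohex-4-ene-1,3-dione
Product: 18 5-hydroxy-2,2,6,6-tetramethyl-4-{(1S)-3-methyl-1-[2,4,6-trihydroxy-3-methyl-5-(3-phenylpropanoyl)phenyl]butyl}cyclohex-4-ene-1,3-dione, via mono-O-benzyl ether 17 (not isolated)
Conditions: H2 (1 atm), 10% Pd/C, EtOAc, rt
Reagents that add atoms: none
Why: Hydrogenolysis of aryl benzyl ethers over palladium on carbon; neutral conditions at room temperature should leave the chelated aryl ketone, the enolised triketone and the methine stereocentre untouched.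

**Compound list**

1 | 2,4,6-trihydroxytoluene | Cc1c(O)cc(O)cc1O | starting material
2 | 3-phenylpropanoyl chloride | O=C(Cl)CCc1ccccc1 | starting material
3 | 1-(2,4,6-trihydroxy-3-methylphenyl)-3-phenylpropan-1-one | Cc1c(O)cc(O)c(C(=O)CCc2ccccc2)c1O | intermediate
4 | 1-{3-[chloro(methoxy)methyl]-2,4,6-trihydroxy-5-methylphenyl}-3-phenylpropan-1-one (racemic; titanium-bound in the flask) | Cc1c(O)c(C(Cl)OC)c(O)c(C(=O)CCc2ccccc2)c1O | intermediate
5 | 2,4,6-trihydroxy-3-methyl-5-(3-phenylpropanoyl)benzaldehyde | Cc1c(O)c(C=O)c(O)c(C(=O)CCc2ccccc2)c1O | intermediate
6 | 4-(benzyloxy)-2,6-dihydroxy-3-methyl-5-(3-phenylpropanoyl)benzaldehyde | Cc1c(O)c(C=O)c(O)c(C(=O)CCc2ccccc2)c1OCc1ccccc1 | intermediate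
7 | 2,4-bis(benzyloxy)-6-hydroxy-3-methyl-5-(3-phenylpropanoyl)benzaldehyde | Cc1c(OCc2ccccc2)c(C=O)c(O)c(C(=O)CCc2ccccc2)c1OCc1ccccc1 | intermediate
8 | isobutylmagnesium bromide | CC(C)C[Mg]Br | starting material
9 | rac-1-[2,4-bis(benzyloxy)-6-hydroxy-5-(1-hydroxy-3-methylbutyl)-3-methylphenyl]-3-phenylpropan-1-one (racemic carbinol) | Cc1c(OCc2ccccc2)c(C(O)CC(C)C)c(O)c(C(=O)CCc2ccccc2)c1OCc1ccccc1 | intermediate
10 | phloroglucinol (benzene-1,3,5-triol) | Oc1cc(O)cc(O)c1 | starting material
11 | 3,5-bis(benzyloxy)-4-methyl-6-(3-methylbutylidene)-2-(3-phenylpropanoyl)cyclohexa-2,4-dien-1-one (alkylidene geometry not defined) | CC1=C(OCc2ccccc2)C(=CCC(C)C)C(=O)C(C(=O)CCc2ccccc2)=C1OCc1ccccc1 | intermediate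
12 | 1-{2,4-bis(benzyloxy)-6-hydroxy-3-methyl-5-[(1R)-3-methyl-1-(2,4,6-trihydroxyphenyl)butyl]phenyl}-3-phenylpropan-1-one | Cc1c(OCc2ccccc2)c(C(=O)CCc2ccccc2)c(O)c([C@H](CC(C)C)c2c(O)cc(O)cc2O)c1OCc1ccccc1 | intermediate
13 | 1-{2,4-bis(benzyloxy)-6-hydroxy-3-methyl-5-[(1R)-3-methyl-1-(2,4,6-trihydroxy-3-methylphenyl)butyl]phenyl}-3-phenylpropan-1-one | Cc1c(OCc2ccccc2)c(C(=O)CCc2ccccc2)c(O)c([C@H](CC(C)C)c2c(O)cc(O)c(C)c2O)c1OCc1ccccc1 | intermediate
14 | 1-{2,4-bis(benzyloxy)-6-hydroxy-3-methyl-5-[(1R)-3-methyl-1-(2,4,6-trihydroxy-3,5-dimethylphenyl)butyl]phenyl}-3-phenylpropan-1-one | Cc1c(OCc2ccccc2)c(C(=O)CCc2ccccc2)c(O)c([C@H](CC(C)C)c2c(O)c(C)c(O)c(C)c2O)c1OCc1ccccc1 | intermediate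
15 | 2-{(1S)-1-[2,4-bis(benzyloxy)-6-hydroxy-3-methyl-5-(3-phenylpropanoyl)phenyl]-3-methylbutyl}-3,5-dihydroxy-4,6,6-trimethylcyclohexa-2,4-dien-1-one | Cc1c(OCc2ccccc2)c(C(=O)CCc2ccccc2)c(O)c([C@H](CC(C)C)C2=C(O)C(C)=C(O)C(C)(C)C2=O)c1OCc1ccccc1 | intermediate
16 | 4-{(1S)-1-[2,4-bis(benzyloxy)-6-hydroxy-3-methyl-5-(3-phenylpropanoyl)phenyl]-3-methylbutyl}-5-hydroxy-2,2,6,6-tetramethylcyclohex-4-ene-1,3-dione | Cc1c(OCc2ccccc2)c(C(=O)CCc2ccccc2)c(O)c([C@H](CC(C)C)C2=C(O)C(C)(C)C(=O)C(C)(C)C2=O)c1OCc1ccccc1 | intermediate
17 | 4-{(1S)-1-[2-(benzyloxy)-4,6-dihydroxy-3-methyl-5-(3-phenylpropanoyl)phenyl]-3-methylbutyl}-5-hydroxy-2,2,6,6-tetramethylcyclohex-4-ene-1,3-dione | Cc1c(O)c(C(=O)CCc2ccccc2)c(O)c([C@H](CC(C)C)C2=C(O)C(C)(C)C(=O)C(C)(C)C2=O)c1OCc1ccccc1 | intermediate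
18 | 5-hydroxy-2,2,6,6-tetramethyl-4-{(1S)-3-methyl-1-[2,4,6-trihydroxy-3-methyl-5-(3-phenylpropanoyl)phenyl]butyl}cyclohex-4-ene-1,3-dione (CNP0188786.1) | Cc1c(O)c(C(=O)CCc2ccccc2)c(O)c([C@H](CC(C)C)C2=C(O)C(C)(C)C(=O)C(C)(C)C2=O)c1O | target

**Step count and risks**

Total steps: 7. Longest linear sequence: 7 (from 1 to 18).

Step 6 (key step). What may go wrong:
- Methylation may run past four methyl groups, by O-methylation of the ring A phenoxide or of the ring B enolate, or by a fifth C-methylation at C2.
- It may stall at mixtures of partly methylated rings.
- The anions may take up oxygen.
- Configuration may be partly lost through ionisation of the methine during the acidic quench, when a neutral triketone and a phenoxide can briefly coexist.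

The fallback brings ring B in already methylated. It sets out from carbinol 9, which is treated under the conditions of step 5 with syncarpic acid F1 (purchased) in place of phloroglucinol. The phosphoric acid (enantiomer as required for (S)-16) again forms quinone methide 11, the enol carbon of syncarpic acid F1 adds to it, and the route is rejoined at 16. Addition of cyclic 1,3-diketones to ortho-quinone methides under chiral phosphoric acids is known chemistry. The acidity of the triketone may feed an uncatalysed racemic pathway, which is why this is the fallback and not the plan.

Step 5. What may go wrong: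
- Facial selectivity may be poor on an alkyl-substituted, fully substituted quinone methide.
- The electron-rich product may be alkylated a second time.
- The quinone methide may be diverted to the styrene tautomer or to dimers.
- Enantiopurity may erode slowly by reversible ionisation of the product.

The fallback replaces asymmetric catalysis by resolution. It sets out from 9 and 10; an achiral acid (diphenyl phosphate) gives the racemic diarylalkane F2, which is separated by preparative chromatography on a chiral stationary phase. The (R)-enantiomer is 12.

Step 3. What may go wrong: the benzylation may fail to discriminate among three phenols that are each conjugated to a carbonyl group, giving regioisomeric ethers or over-alkylation. Any di-O-benzyl isomer still leaves a hydroxyl ortho or para to the future methine, so the later chemistry is not closed off in principle, but a single isomer is wanted. The fallback sets out from 5. Exhaustive benzylation (excess BnBr, K2CO3, DMF, warm) gives the tri-O-benzyl aldehyde F3. MgBr2·OEt2 in PhMe/Et2O then removes the benzyl group on the oxygen between the two carbonyl groups, the only one that can be chelated from both sides. The route is rejoined at 7.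

Step 4. What may go wrong:
- The branched Grignard reagent may reduce the hindered aldehyde by β-hydride transfer.
- The ketone may be attacked or enolised.
- The magnesium alkoxide may eliminate to a quinone methide that takes up a second isobutyl group.

The fallback avoids the carbinol. It sets out from 7; Wittig olefination with the ylide from isobutyltriphenylphosphonium bromide (excess, one equivalent being consumed by the phenol) gives the ortho-hydroxystyrene F4. Under the phosphoric acid of step 5, the ortho-hydroxystyrene F4 is protonated at the alkene carbon remote from the ring to give the same quinone methide 11, and the route is rejoined at 12.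

**Further compounds**

F1 | step 6 | syncarpic acid (5-hydroxy-2,2,6,6-tetramethylcyclohex-4-ene-1,3-dione) | CC1(C)C(=O)C=C(O)C(C)(C)C1=O
F2 | step 5 | rac-1-{2,4-bis(benzyloxy)-6-hydroxy-3-methyl-5-[3-methyl-1-(2,4,6-trihydroxyphenyl)butyl]phenyl}-3-phenylpropan-1-one (racemate of 12) | Cc1c(OCc2ccccc2)c(C(=O)CCc2ccccc2)c(O)c(C(CC(C)C)c2c(O)cc(O)cc2O)c1OCc1ccccc1
F3 | step 3 | 2,4,6-tris(benzyloxy)-3-methyl-5-(3-phenylpropanoyl)benzaldehyde | Cc1c(OCc2ccccc2)c(C=O)c(OCc2ccccc2)c(C(=O)CCc2ccccc2)c1OCc1ccccc1
F4 | step 4 | 1-{2,4-bis(benzyloxy)-6-hydroxy-3-methyl-5-[(1Z)-3-methylbut-1-en-1-yl]phenyl}-3-phenylpropan-1-one (Z expected as the main isomer; either serves) | Cc1c(OCc2ccccc2)c(/C=C\C(C)C)c(O)c(C(=O)CCc2ccccc2)c1OCc1ccccc1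
A1 | alternative 1 | 4-{1-[4-ethoxy-6-hydroxy-3-methyl-2-(triisopropylsilyloxy)phenyl]-3-methylbutyl}-5-methoxy-2,2,6,6-tetramethylcyclohex-4-ene-1,3-dione, methine as in the target | Cc1c(OCC)cc(O)c([C@H](CC(C)C)C2=C(OC)C(C)(C)C(=O)C(C)(C)C2=O)c1O[Si](C(C)C)(C(C)C)C(C)C
A2 | alternative 1 | 5-methoxy-2,2,6,6-tetramethyl-4-[5-methyl-1-(triisopropylsilyloxy)hex-1-yn-3-yl]cyclohex-4-ene-1,3-dione, single enantiomer | CC(C)[Si](C(C)C)(C(C)C)OC#C[C@H](CC(C)C)C1=C(OC)C(C)(C)C(=O)C(C)(C)C1=O
A3 | alternative 1 | 3-ethoxy-2-methylcyclobut-2-en-1-one | CCOC1=C(C)C(=O)C1
A4 | alternative 2 | tri-O-benzyl enol methyl ether of the target | Cc1c(OCc2ccccc2)c(C(=O)CCc2ccccc2)c(OCc2ccccc2)c([C@H](CC(C)C)C2=C(OC)C(C)(C)C(=O)C(C)(C)C2=O)c1OCc1ccccc1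
A5 | alternative 2 | 2,4,6-trifluoro analogue of A4 (fluorine in place of each benzyloxy group) | Cc1c(F)c(C(=O)CCc2ccccc2)c(F)c([C@H](CC(C)C)C2=C(OC)C(C)(C)C(=O)C(C)(C)C2=O)c1F
A6 | alternative 2 | sodium benzyloxide | [Na+].[O-]Cc1ccccc1
A7 | alternative 3 | des-acyl di-O-benzyl target | Cc1c(OCc2ccccc2)cc(OCc2ccccc2)c([C@H](CC(C)C)C2=C(O)C(C)(C)C(=O)C(C)(C)C2=O)c1O
A8 | alternative 3 | 5,7-bis(benzyloxy)-8-methyl-4-(2-methylpropyl)-3,4-dihydro-2H-chromen-2-one, single enantiomer at C4 | Cc1c(OCc2ccccc2)cc(OCc2ccccc2)c2c1OC(=O)C[C@H]2CC(C)C
A9 | alternative 3 | methyl 2,2,4-trimethyl-3-oxopentanoate | COC(=O)C(C)(C)C(=O)C(C)C
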